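Everything rests on cutting ring C of the flavone at C4–C4a. This leads back to a (Z)-3-aryloxy-3-arylacrylic acid that already holds the O1–C2 bond and the hindered ring B. Activating the acid as a mixed anhydride lets its acyl carbon acylate ring A intramolecularly, so one operation forms the last skeletal bond and closes the pyranone. The step exploits C4a of ring A: both its ring neighbours bear oxygen (C8a with O1, C5 with O5), the C7 methoxy group stands para to it, and it is the only open position ortho to O1. The precursor carries O5 as a benzyl ether and arises from phenol addition to an aryl propiolate.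

Key step: step 7

Assumption: the conjugate adduct and all later acrylates are drawn as the Z isomer (aryloxy cis to the carboxyl carbon). This is the geometry expected from anti addition and from the bulk of ring B. Any E isomer can be carried along, because the geometry equilibrates under the acid of the ring closure.

Step 1
Reactants: 1 2,6-dimethoxybenzaldehyde
Product: 2 2-(2,2-dibromovinyl)-1,3-dimethoxybenzene
Conditions: CBr4, PPh3, Zn dust, CH2Cl2, 0 °C → rt
Reagents that add atoms: carbon tetrabromide, BrC(Br)(Br)Br
Why: First stage of the Corey–Fuchs sequence, in which the ylide Ph3P=CBr2 made in the flask undergoes a Wittig-type olefination with the non-enolisable aldehyde, and zinc as halogen acceptor keeps Lewis-acidic phosphorus bromides away from the aryl methyl ethers.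

Step 2
Reactants: 2 2-(2,2-dibromovinyl)-1,3-dimethoxybenzene; 3 methyl chloroformate
Product: 5 methyl 3-(2,6-dimethoxyphenyl)propiolate, via lithium acetylide 4 (not isolated)
Conditions: n-BuLi (2.1 equiv), THF, −78 °C; then ClCO2Me (3), −78 °C → rt
Reagents that add atoms: none
Why: Second stage of the Corey–Fuchs sequence, in which bromine–lithium exchange, Fritsch–Buttenberg–Wiechell-type loss of LiBr and deprotonation give acetylide 4, which is C-acylated by the chloroformate, while ring lithiation next to a methoxy group is too slow at −78 °C to interfere.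

Step 3
Reactants: 5 methyl 3-(2,6-dimethoxyphenyl)propiolate; 6 3-hydroxy-4,5-dimethoxybenzaldehyde
Product: 7 methyl (Z)-3-(2,6-dimethoxyphenyl)-3-(5-formyl-2,3-dimethoxyphenoxy)acrylate
Conditions: K2CO3 (0.5 equiv), DMF, 80 °C
Reagents that add atoms: none
Why: Base-mediated oxa-Michael addition of a phenoxide to an aryl alkynoate, the classical entry to β-aryloxycinnamates, in which anti addition and the bulk of ring B both place the aryloxy group cis to the ester (Z), and the non-enolisable aldehyde is a spectator.

Step 4
Reactants: 7 methyl (Z)-3-(2,6-dimethoxyphenyl)-3-(5-formyl-2,3-dimethoxyphenoxy)acrylate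
Product: 9 methyl (Z)-3-(2,6-dimethoxyphenyl)-3-(5-hydroxy-2,3-dimethoxyphenoxy)acrylate, via aryl formate 8 (not isolated)
Conditions: mCPBA (1.3 equiv), CH2Cl2, 0 °C → rt; then Et3N (cat.), MeOH, rt
Reagents that add atoms: mCPBA (3-chloroperoxybenzoic acid), OOC(=O)c1cccc(Cl)c1
Why: Baeyer–Villiger oxidation of an electron-rich benzaldehyde (aryl migration helped by the para methoxy group, as in the 3,4,5-trialkoxybenzaldehyde series) followed by mild methanolysis of the formate; a peracid is chosen because alkaline peroxide needs a free ortho or para hydroxyl and would attack the ester, the push–pull alkene is too electron-poor to be epoxidised, and the methyl ester cannot scramble in methanol.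

Step 5
Reactants: 9 methyl (Z)-3-(2,6-dimethoxyphenyl)-3-(5-hydroxy-2,3-dimethoxyphenoxy)acrylate
Product: 10 methyl (Z)-3-[5-(benzyloxy)-2,3-dimethoxyphenoxy]-3-(2,6-dimethoxyphenyl)acrylate
Conditions: BnBr, K2CO3, DMF, rt
Reagents that add atoms: benzyl bromide, BrCc1ccccc1
Why: Williamson ether synthesis on the only free, unhindered phenol, which keeps O5 a full donor for the ring closure and is removable under neutral conditions at the end.

Step 6
Reactants: 10 methyl (Z)-3-[5-(benzyloxy)-2,3-dimethoxyphenoxy]-3-(2,6-dimethoxyphenyl)acrylate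
Product: 11 (Z)-3-[5-(benzyloxy)-2,3-dimethoxyphenoxy]-3-(2,6-dimethoxyphenyl)acrylic acid
Conditions: LiOH, THF–MeOH–H2O, rt; then 1 M HCl, 0 °C
Reagents that add atoms: lithium hydroxide, [Li+].[OH-]
Why: Ester saponification at the unhindered methyl ester carbonyl, while the β-carbon is shielded from hydroxide addition–elimination by ring B and its two methoxy groups, as in the classical hydrolysis of β-aryloxycinnamates.

Step 7
Reactants: 11 (Z)-3-[5-(benzyloxy)-2,3-dimethoxyphenoxy]-3-(2,6-dimethoxyphenyl)acrylic acid
Product: 13 5-(benzyloxy)-2-(2,6-dimethoxyphenyl)-7,8-dimethoxy-4H-chromen-4-one, via mixed trifluoroacetic anhydride 12 (not isolated)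
Conditions: (CF3CO)2O (3 equiv), CH2Cl2 (0.05 M), 0 °C → rt
Reagents that add atoms: none
Why: The acid is converted into mixed anhydride 12, whose acyl carbon (or the acylium ion left after loss of trifluoroacetate) is attacked by C4a of ring A, and loss of the C4a proton from the arenium ion restores aromaticity and leaves the new C4–C4a bond. This is an intramolecular Friedel–Crafts acylation, the long-known closing move of flavone syntheses from β-aryloxycinnamic acids. Ring C closes as a six-membered ring in a 6-exo-trig sense at the activated carbonyl (the C=O stays outside the new ring), the Z alkene holding O1 and C4 on the same side, and any E isomer reaches this geometry by reversible protonation at the α-carbon (future C3) of the push–pull alkene. No stereocentre is formed. The step needs site selectivity on ring A, and the tether secures it: C8, the other carbon ortho to O1, bears a methoxy group and C6 cannot be reached, whereas C4a is activated by O1, O5 and the para C7 methoxy group, and ring B cannot compete by indenone formation because both its ortho carbons are methoxylated. Fast anhydrous formation of 12 shuts off protodecarboxylation of the acid, and the only acid present, dilute CF3CO2H, should leave the benzyl ether in place.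

Step 8
Reactants: 13 5-(benzyloxy)-2-(2,6-dimethoxyphenyl)-7,8-dimethoxy-4H-chromen-4-one
Product: 14 Altisin, 5-hydroxy-2-(2,6-dimethoxyphenyl)-7,8-dimethoxy-4H-chromen-4-one
Conditions: H2 (1 atm), Pd/C (10 wt %), EtOAc–MeOH, rt
Reagents that add atoms: none
Why: Catalytic hydrogenolysis of an aryl benzyl ether, under which the methyl ethers are inert and the hindered C2–C3 bond of the vinylogous ester is not reduced at atmospheric pressure if the reaction is stopped after one equivalent of hydrogen.

Compound list
1 | 2,6-dimethoxybenzaldehyde | COc1cccc(OC)c1C=O | starting material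
2 | 2-(2,2-dibromovinyl)-1,3-dimethoxybenzene | COc1cccc(OC)c1C=C(Br)Br | intermediate
3 | methyl chloroformate | COC(Cl)=O | starting material
4 | lithium (2,6-dimethoxyphenyl)acetylide | [Li]C#Cc1c(OC)cccc1OC | intermediate
5 | methyl 3-(2,6-dimethoxyphenyl)propiolate | COC(=O)C#Cc1c(OC)cccc1OC | intermediate
6 | 3-hydroxy-4,5-dimethoxybenzaldehyde | COc1cc(C=O)cc(O)c1OC | starting material
7 | methyl (Z)-3-(2,6-dimethoxyphenyl)-3-(5-formyl-2,3-dimethoxyphenoxy)acrylate | COC(=O)/C=C(\Oc1cc(C=O)cc(OC)c1OC)c1c(OC)cccc1OC | intermediate
8 | methyl (Z)-3-(2,6-dimethoxyphenyl)-3-[5-(formyloxy)-2,3-dimethoxyphenoxy]acrylate | COC(=O)/C=C(\Oc1cc(OC=O)cc(OC)c1OC)c1c(OC)cccc1OC | intermediate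
9 | methyl (Z)-3-(2,6-dimethoxyphenyl)-3-(5-hydroxy-2,3-dimethoxyphenoxy)acrylate | COC(=O)/C=C(\Oc1cc(O)cc(OC)c1OC)c1c(OC)cccc1OC | intermediate
10 | methyl (Z)-3-[5-(benzyloxy)-2,3-dimethoxyphenoxy]-3-(2,6-dimethoxyphenyl)acrylate | COC(=O)/C=C(\Oc1cc(OCc2ccccc2)cc(OC)c1OC)c1c(OC)cccc1OC | intermediate
11 | (Z)-3-[5-(benzyloxy)-2,3-dimethoxyphenoxy]-3-(2,6-dimethoxyphenyl)acrylic acid | OC(=O)/C=C(\Oc1cc(OCc2ccccc2)cc(OC)c1OC)c1c(OC)cccc1OC | intermediate
12 | (Z)-3-[5-(benzyloxy)-2,3-dimethoxyphenoxy]-3-(2,6-dimethoxyphenyl)acrylic trifluoroacetic anhydride | O=C(OC(=O)C(F)(F)F)/C=C(\Oc1cc(OCc2ccccc2)cc(OC)c1OC)c1c(OC)cccc1OC | intermediate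
13 | 5-(benzyloxy)-2-(2,6-dimethoxyphenyl)-7,8-dimethoxy-4H-chromen-4-one | COc1cccc(OC)c1-c1cc(=O)c2c(OCc3ccccc3)cc(OC)c(OC)c2o1 | intermediate
14 | Altisin, 5-hydroxy-2-(2,6-dimethoxyphenyl)-7,8-dimethoxy-4H-chromen-4-one | COc1cccc(OC)c1-c1cc(=O)c2c(O)cc(OC)c(OC)c2o1 | target

Total step count: 8. Longest linear sequence: 8 steps (1 → 14); 3 and 6 are bought and enter directly.

Steps most likely to fail

Step 7. The vinylogous, donor-stabilised acyl electrophile may react too slowly under activation mild enough for the benzyl ether. Debenzylation, benzyl migration or trifluoroacetylation of ring A could then overtake ring closure. The fallback changes the protecting-group plan and the endgame so that forcing acid becomes permissible. It sets out from phenol 9 and comes back at target 14.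
- O-Methylation of 9 (MeI, K2CO3, DMF) should give methyl (Z)-3-(2,6-dimethoxyphenyl)-3-(2,3,5-trimethoxyphenoxy)acrylate F1.
- Saponification (LiOH, then HCl) should give (Z)-3-(2,6-dimethoxyphenyl)-3-(2,3,5-trimethoxyphenoxy)acrylic acid F2.
- Cyclodehydration in P2O5/MeSO3H (Eaton's reagent, rt → 50 °C), to which no group of F2 is sensitive, should give 2-(2,6-dimethoxyphenyl)-5,7,8-trimethoxy-4H-chromen-4-one F3.
- BCl3 in CH2Cl2 (−78 → 0 °C) should then cleave only the 5-O-methyl group, since only that oxygen can form a six-membered boron chelate with the C4 carbonyl. This gives 14.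

Step 3. Conversion may stall because the β-carbon of the alkynoate is deactivated by the electron-rich ring B and screened by its two methoxy groups. Retro-addition could also set in at the temperature needed. The fallback replaces conjugate addition by a metal-catalysed vinyl C–O coupling. It sets out from alkynoate 5 and comes back at 7.
- Hydroiodination of 5 (NaI, AcOH, 100 °C, anti addition under acid activation) should give methyl (Z)-3-(2,6-dimethoxyphenyl)-3-iodoacrylate F4.
- An Ullmann-type coupling of F4 with phenol 6 (CuI cat., N,N-dimethylglycine, Cs2CO3, dioxane, 90 °C) proceeds with retention of alkene geometry and should give 7.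

Step 4. Three processes could erode the step: hydride migration in place of aryl migration, peracid attack at the enol-ether alkene, and exchange of the aryloxy group during methanolysis. The fallback moves the oxidation onto the simple benzaldehyde, before ring A meets the alkynoate. It sets out from 6 and comes back at 10.
- Protection of 6 (MOMCl, i-Pr2NEt, CH2Cl2) should give 3,4-dimethoxy-5-(methoxymethoxy)benzaldehyde F5.
- mCPBA should give 3,4-dimethoxy-5-(methoxymethoxy)phenyl formate F6, and methanolysis (Et3N, MeOH) should give 3,4-dimethoxy-5-(methoxymethoxy)phenol F7.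
- Benzylation (BnBr, K2CO3, DMF) should give 5-(benzyloxy)-1,2-dimethoxy-3-(methoxymethoxy)benzene F8.
- Acetal cleavage (HCl cat., MeOH, 40 °C) should give 5-(benzyloxy)-2,3-dimethoxyphenol F9.
- This more nucleophilic phenol is added to 5 under the conditions of step 3 (K2CO3, DMF, 80 °C) to give 10 directly.

Further compounds
F1 | step 7 | methyl (Z)-3-(2,6-dimethoxyphenyl)-3-(2,3,5-trimethoxyphenoxy)acrylate | COC(=O)/C=C(\Oc1cc(OC)cc(OC)c1OC)c1c(OC)cccc1OC
F2 | step 7 | (Z)-3-(2,6-dimethoxyphenyl)-3-(2,3,5-trimethoxyphenoxy)acrylic acid | OC(=O)/C=C(\Oc1cc(OC)cc(OC)c1OC)c1c(OC)cccc1OC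
F3 | step 7 | 2-(2,6-dimethoxyphenyl)-5,7,8-trimethoxy-4H-chromen-4-one | COc1cccc(OC)c1-c1cc(=O)c2c(OC)cc(OC)c(OC)c2o1
F4 | step 3 | methyl (Z)-3-(2,6-dimethoxyphenyl)-3-iodoacrylate | COC(=O)/C=C(\I)c1c(OC)cccc1OC
F5 | step 4 | 3,4-dimethoxy-5-(methoxymethoxy)benzaldehyde | COCOc1cc(C=O)cc(OC)c1OC
F6 | step 4 | 3,4-dimethoxy-5-(methoxymethoxy)phenyl formate | COCOc1cc(OC=O)cc(OC)c1OC
F7 | step 4 | 3,4-dimethoxy-5-(methoxymethoxy)phenol | COCOc1cc(O)cc(OC)c1OC
F8 | step 4 | 5-(benzyloxy)-1,2-dimethoxy-3-(methoxymethoxy)benzene | COCOc1cc(OCc2ccccc2)cc(OC)c1OC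
F9 | step 4 | 5-(benzyloxy)-2,3-dimethoxyphenol | Oc1cc(OCc2ccccc2)cc(OC)c1OC
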